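## The problem

Target 18 is a flat, achiral flavone: a benzopyran-4-one (rings A and C) carrying ring B at C2. There is no stereocentre to set and none that could steer another. The difficulty lies in regiochemistry and in telling six oxygen substituents apart.

Ring C is fully substituted, with the aryl group at C2, a methoxy group at C3 and the carbonyl at C4. C4 sits peri to the 5-methoxy group, so the C4a–C4 bond must be made at a ring-A carbon flanked by two oxygen-bearing neighbours (C5 and C8a).

Only the oxygen at C5' is free. It cannot be released at the end by selective demethylation, because Lewis acids attack the 5- and 3-methoxy groups beside the carbonyl first. Ring B therefore has to arrive with this one oxygen masked differently.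

The 3-methoxy group is best carried in from the start. Hydroxylating a finished flavone at C3 costs steps and exposes two electron-rich rings to oxidants.

Three points are sensitive on the way:
- methyl ethers next to carbonyl groups, which are cleaved by Lewis acids;
- the hydroquinone-monoether pattern of ring B once its phenol is free, which is prone to oxidation;
- any open 1,3-diketone, which can suffer nucleophilic acyl cleavage.

The feature that opens the plan is C4 itself. It is a lone carbonyl carbon bound only to C4a of ring A and to C3, so it can come from carbon monoxide. C2 and C3, with the C3 oxygen, come together as an aryl methoxymethyl ketone that has a single enolisable position.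

## Retrosynthesis

**18 to 16.** The first cut opens ring C of 18 at O1–C2 and leads to the o-hydroxyaryl 1,3-diketone 17. This is the ring-C bond whose formation is most dependable, because a phenol beside a 1,3-diketone adds to the far carbonyl and loses water under mild acid. Cutting O1–C8a would need an aryl–oxygen coupling at a crowded carbon. Cutting C2–C1' would need a 2-halochromone that must itself be built. Only the ring-A phenol of 17 can reach a carbonyl through a six-membered transition state, since the 5'-hydroxyl is meta to the side chain. Because the closure runs in acid, both phenols are masked as methoxymethyl acetals in 16. One acid treatment is then asked to remove both acetals and close the ring.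

**16 to 4, 13 and 12.** In 16, C4 is cut out on both sides (C4a–C4 and C3–C4), giving aryl iodide 4, carbon monoxide 13 and ketone 12. The neighbouring cuts are the classical ones:
- C2–C3 calls for a ring-A methoxyacetophenone plus an activated ring-B acid.
- C3–C4 alone calls for a 2,6-dioxygenated benzoyl donor, which is sluggish as an electrophile and awkward to activate beside an acetal.

Taking C4 as 13 removes every acyl donor. Ring A shrinks to an iodide, and two skeletal bonds form in one convergent step joining halves of similar size. The forward reaction must insert 13 faster than it arylates the enolate directly, and it must react through carbon rather than oxygen. It must do both at a doubly ortho-substituted centre.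

**4 to 1.** The C–I bond of 4 goes back to a C–H bond of acetal 2, and 2 to 3,5-dimethoxyphenol 1. The acetal does double duty as the mask of O1 and as the stronger ortho-director. Lithiation should therefore fall between acetal and methoxy oxygen, not between the two methoxy groups. Electrophilic iodination of 1 would have to rely on steric bias alone and is kept in reserve.

**12 to 8 and 9.** Ketone 12 is cut at C1'–C2 into aryl bromide 8, used as its lithium derivative, and Weinreb amide 9. The shorter-looking Friedel–Crafts methoxyacetylation is set aside for two reasons. An α-alkoxy acylium ion sheds 13 under Lewis acids and leaves a methoxymethyl cation, so alkylation competes with acylation. The same Lewis acids strip methyl ethers ortho to the new carbonyl and would not tolerate an acetal. With the polarity reversed no Lewis acid remains in the route, and this is what allows the acetal on ring B.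

**8 to 5.** Bromide 8 comes from phenol 7 by acetal formation, and 7 from 5-bromo-2,4-dimethoxybenzaldehyde 5 by exchange of formyl for hydroxyl. In 5 all four ring-B substituents already stand correctly: bromine marks C1' and the formyl group marks the C5' oxygen. The two methoxy groups ortho and para to the formyl group are what an aryl-migrating peracid oxidation needs.

## Roads not taken

**Alternative 1:** The cut removes ring A as a whole. C5–C6, C7–C8 and C4a–C5 are broken. This leaves methoxyacetylene A3 and diazoketone A2, a 2-aryl-3-methoxypyran-4-one with a diazoacetyl group on the future C8a. A2 is traced to kojic acid A1, which supplies ring C and its 3-oxygen.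

In the forward Danheiser benzannulation, irradiation of A2 triggers a Wolff rearrangement to a vinylketene and A3 adds to it in a [2+2] manner. Heating then takes the cyclobutenone through four-electron opening and six-electron closure to A4.

- Merits: three C–C bonds and a benzene ring form in one operation, which is more than the chosen key step achieves. The regiochemistry is fixed by the polarity of the ynol ether, and the crowded C4a–C4 bond is present from the start.
- Weak points:
  - The 5-hydroxyl that the method delivers is unwanted and must be methylated although it is hydrogen-bonded to C4=O.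
  - A2 needs O-methylation, oxidation of the hydroxymethyl group, halogenation, cross-coupling to bring in ring B and a diazoalkane acylation, all in one line.
  - A3 is volatile and prone to polymerise.
  - The pyranone absorbs in the range of the Wolff step and has photochemistry of its own.
  - The alkene entering the six-electron closure is the electron-poor C4a=C8a bond.
- Comparison: with methylation and debenzylation after A4, the line runs to about ten linear steps against five. The chosen plan gives up the elegance of building ring A. In return, ring A with its correct oxygen pattern is simply bought as 1.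

**Alternative 2:** Ring C is cut at C3–C4 and O1–C2 at the flavylium oxidation level. 2-Hydroxy-4,6-dimethoxybenzaldehyde A5 supplies ring A with C4 as an aldehyde carbon. The O-benzyl analogue A6 of ketone 12 supplies C2, C3 and ring B. In anhydrous mineral acid the enol of A6 condenses with the aldehyde and the phenol closes on C2 to give flavylium chloride A7.

- Merits: A5 is a catalogue compound, and no metal or gas is needed. Fragment union and ring closure coincide, and such salts tend to separate from the medium. Up to A7 this road is better than the chosen one, because it saves the two steps to 4 and the separate closure.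
- Weak points:
  - C4 arrives as CH and must be raised to a carbonyl.
  - Oxygen nucleophiles add to flavylium ions at C2, where the hemiketal opens to a chalcone. They do not add at C4, which in A7 is also screened by the 5-methoxy group.
  - Peroxidic oxidants cleave C2–C3 in a Baeyer–Villiger sense.
  - A detour through a 4H-flavene and allylic oxidation would have to spare an enol ether and two electron-rich rings.
  - Acetals cannot be used in dry acid, hence the benzyl group and a closing hydrogenolysis.
- Comparison: the step on which the target depends has no dependable method. The chosen plan pays with the preparation of 4 and the handling of 13, and in return C4 carries its oxygen from the moment it enters.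

**Alternative 3:** O1–C8a, C4–C4a and O1–C2 are cut. Ring A becomes 3,5-dimethoxybenzyne A9, released by fluoride from o-silylaryl triflate A8. The rest is arylpropiolic acid A10.

The carboxylate adds to the aryne carbon remote from the neighbouring methoxy group. The aryl anion beside that methoxy group takes over the acyl group, and the o-acylphenoxide adds 6-endo-dig to the ynone to give A11.

- Merits: three bonds and ring C form in one metal-free operation. The innate aryne regiochemistry matches the 5,7-pattern, and the crowded C4a–C4 bond is made intramolecularly. In bonds per step this is superior to the chosen key step.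
- Weak points:
  - A11 has hydrogen at C3 and an alkyne cannot carry the 3-methoxy group. C3 hydroxylation, methylation and debenzylation must therefore follow, with oxidants or strong base acting on a molecule with two electron-rich rings.
  - A8 takes about four steps from 1, and A10 about three from a ring-B aldehyde.
  - Proton transfer from the acid to the aryl anion stops the cascade at a plain aryl ester.
  - 5-exo-dig closure to an aurone competes.
- Comparison: the chosen plan closes no ring in its key step, but it carries the 3-methoxy group in 12 and needs only one step afterwards.

Key step: step 6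

Remark: diketones 16 and 17 are drawn as chelated enols (enol OH syn to the C4 carbonyl) and should equilibrate with their diketo forms without consequence for the route; 5 and 9 are taken as catalogue compounds.

## Steps

Step 1
Reactants: 1 3,5-dimethoxyphenol
Product: 2 1,3-dimethoxy-5-(methoxymethoxy)benzene
Conditions: MOMCl, K2CO3, acetone, 0 °C to rt
Reagents that add atoms: chloromethyl methyl ether, COCCl
Why: Williamson-type O-alkylation of the phenoxide by a hard, very reactive α-chloro ether. The acetal later serves as ortho-director and as the acid-labile mask of O1.

Step 2
Reactants: 2 1,3-dimethoxy-5-(methoxymethoxy)benzene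
Product: 4 2-iodo-1,5-dimethoxy-3-(methoxymethoxy)benzene, via aryllithium 3 (not isolated)
Conditions: n-BuLi, THF, 0 °C to rt; then I2, THF, −78 °C; aq. Na2S2O3 wash
Reagents that add atoms: iodine, II
Why: Directed ortho-metalation, in which the bidentate acetal is a stronger director than methoxy and two equivalent sites between acetal and methoxy stand against one between the methoxy groups. Iodine traps 3 quickly at low temperature.

Step 3
Reactants: 5 5-bromo-2,4-dimethoxybenzaldehyde
Product: 7 5-bromo-2,4-dimethoxyphenol, via aryl formate 6 (not isolated)
Conditions: mCPBA, CH2Cl2, 0 °C to rt; aq. NaHCO3 wash; then K2CO3 (cat.), MeOH, rt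
Reagents that add atoms: 3-chloroperoxybenzoic acid, OOC(=O)c1cccc(Cl)c1
Why: Baeyer–Villiger oxidation of an aldehyde (Dakin-type exchange); the ortho and para methoxy groups favour aryl over hydride migration, so formate 6 should form rather than the acid. Aryl formates transesterify readily with methanol, and the aryl bromide is inert.

Step 4
Reactants: 7 5-bromo-2,4-dimethoxyphenol
Product: 8 1-bromo-2,4-dimethoxy-5-(methoxymethoxy)benzene
Conditions: MOMCl, K2CO3, acetone, 0 °C to rt
Reagents that add atoms: chloromethyl methyl ether, COCCl
Why: The same Williamson-type acetal formation as in step 1. Using the same mask as on ring A lets one acid step finish the synthesis.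

Step 5
Reactants: 8 1-bromo-2,4-dimethoxy-5-(methoxymethoxy)benzene; 9 N,2-dimethoxy-N-methylacetamide
Product: 12 1-[2,4-dimethoxy-5-(methoxymethoxy)phenyl]-2-methoxyethan-1-one, via aryllithium 10 (not isolated), via lithium hemiaminal alkoxide 11 (not isolated)
Conditions: n-BuLi, THF, −78 °C; then 9, −78 to 0 °C; aq. NH4Cl
Reagents that add atoms: none
Why: Bromine–lithium exchange at −78 °C outruns any directed deprotonation. In the Weinreb ketone synthesis the chelated adduct 11 holds until the quench, so no second addition occurs. No Lewis acid touches the ethers or the acetal.

Step 6
Reactants: 4 2-iodo-1,5-dimethoxy-3-(methoxymethoxy)benzene; 12 1-[2,4-dimethoxy-5-(methoxymethoxy)phenyl]-2-methoxyethan-1-one; 13 carbon monoxide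
Product: 16 1-[2,4-dimethoxy-6-(methoxymethoxy)phenyl]-3-[2,4-dimethoxy-5-(methoxymethoxy)phenyl]-2-methoxypropane-1,3-dione (chelated enol), via sodium enolate 14 (not isolated), via sodium diketonate 15 (not isolated)
Conditions: 12 (2 equiv), NaN(SiMe3)2 (2 equiv), THF, 0 °C to rt; then 4, Pd(dba)2 (5 mol%), dppp [1,3-bis(diphenylphosphino)propane] (6 mol%), CO (1 atm), 1,4-dioxane, 80 °C; aq. NH4Cl
Reagents that add atoms: none
Why: This is the palladium-catalysed carbonylative α-arylation of a ketone, known for aryl iodides and aryl alkyl ketone enolates as a route to 1,3-diketones. Zerovalent palladium adds to the C–I bond of 4, and the electron-rich, crowded aryl group migrates readily to bound 13, which makes C4a–C4 and puts a carbonyl spacer between the metal and the two ortho substituents. Enolate 14 then replaces iodide on the aroyl complex of divalent palladium, and reductive elimination makes C3–C4. No ring closes, and C3 is not a lasting stereocentre because the product is deprotonated at once to the planar chelate 15 by the second equivalent of 14, whose ketone is recovered. Carbonylative rather than direct arylation is secured by the ortho substituents, which slow reductive elimination from an arylpalladium enolate, together with the CO atmosphere and the chelating bisphosphine. Carbon rather than oxygen acylation is secured thermodynamically, since any enol ester formed is itself an acyl donor towards 14 and the irreversible formation of 15 drains the system to the diketone. Ketone 12 can enolise in one direction only, and pre-forming 14 leaves no free amide base to intercept the aroyl complex. Acetals and methyl ethers are inert to this basic medium.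

Step 7
Reactants: 16 1-[2,4-dimethoxy-6-(methoxymethoxy)phenyl]-3-[2,4-dimethoxy-5-(methoxymethoxy)phenyl]-2-methoxypropane-1,3-dione (chelated enol)
Product: 18 5'-hydroxy-3,5,7,2',4'-pentamethoxyflavone, via bisphenol diketone 17 (not isolated)
Conditions: conc. aq. HCl (cat.), MeOH, 60 °C
Reagents that add atoms: none
Why: Acid-catalysed acetal exchange with methanol frees both phenols. The ring-A phenol of 17 then adds 6-exo-trig to the C2 carbonyl and water is lost, the classical cyclodehydration that ends Baker–Venkataraman-type flavone syntheses. The 5'-hydroxyl cannot reach a carbonyl, and aryl methyl ethers withstand dilute HCl.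

## Compound list

1 | 3,5-dimethoxyphenol | COc1cc(O)cc(OC)c1 | starting material
2 | 1,3-dimethoxy-5-(methoxymethoxy)benzene | COCOc1cc(OC)cc(OC)c1 | intermediate
3 | [2,4-dimethoxy-6-(methoxymethoxy)phenyl]lithium | [Li]c1c(OC)cc(OC)cc1OCOC | intermediate
4 | 2-iodo-1,5-dimethoxy-3-(methoxymethoxy)benzene | COCOc1cc(OC)cc(OC)c1I | intermediate
5 | 5-bromo-2,4-dimethoxybenzaldehyde | COc1cc(OC)c(C=O)cc1Br | starting material
6 | 5-bromo-2,4-dimethoxyphenyl formate | COc1cc(OC)c(OC=O)cc1Br | intermediate
7 | 5-bromo-2,4-dimethoxyphenol | COc1cc(OC)c(O)cc1Br | intermediate
8 | 1-bromo-2,4-dimethoxy-5-(methoxymethoxy)benzene | COCOc1cc(Br)c(OC)cc1OC | intermediate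
9 | N,2-dimethoxy-N-methylacetamide | COCC(=O)N(C)OC | starting material
10 | [2,4-dimethoxy-5-(methoxymethoxy)phenyl]lithium | [Li]c1cc(OCOC)c(OC)cc1OC | intermediate
11 | lithium 1-[2,4-dimethoxy-5-(methoxymethoxy)phenyl]-2-methoxy-1-[methoxy(methyl)amino]ethan-1-olate (racemic tetrahedral adduct) | COCC([O-])(N(C)OC)c1cc(OCOC)c(OC)cc1OC.[Li+] | intermediate
12 | 1-[2,4-dimethoxy-5-(methoxymethoxy)phenyl]-2-methoxyethan-1-one | COCC(=O)c1cc(OCOC)c(OC)cc1OC | intermediate
13 | carbon monoxide | [C-]#[O+] | starting material
14 | sodium (Z)-1-[2,4-dimethoxy-5-(methoxymethoxy)phenyl]-2-methoxyethen-1-olate | CO/C=C(\[O-])c1cc(OCOC)c(OC)cc1OC.[Na+] | intermediate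
15 | sodium salt of 16 (chelated diketonate) | COCOc1cc(OC)cc(OC)c1C(=O)/C(OC)=C(\[O-])c1cc(OCOC)c(OC)cc1OC.[Na+] | intermediate
16 | 1-[2,4-dimethoxy-6-(methoxymethoxy)phenyl]-3-[2,4-dimethoxy-5-(methoxymethoxy)phenyl]-2-methoxypropane-1,3-dione, drawn as the (2E)-3-hydroxy-2-methoxyprop-2-en-1-one with enol OH syn to the carbonyl | COCOc1cc(OC)cc(OC)c1C(=O)/C(OC)=C(\O)c1cc(OCOC)c(OC)cc1OC | intermediate
17 | 1-(2-hydroxy-4,6-dimethoxyphenyl)-3-(5-hydroxy-2,4-dimethoxyphenyl)-2-methoxypropane-1,3-dione, drawn as chelated enol | COc1cc(O)c(C(=O)/C(OC)=C(\O)c2cc(O)c(OC)cc2OC)c(OC)c1 | intermediate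
18 | 5'-hydroxy-3,5,7,2',4'-pentamethoxyflavone | COc1cc(OC)c2c(=O)c(OC)c(-c3cc(O)c(OC)cc3OC)oc2c1 | target

## Step count and risks

Total steps: 7. Longest linear sequence: 5 (steps 3, 4, 5, 6, 7).

**Step 6 (key step).** The enolate is branched at its nucleophilic carbon by the methoxy group. It must be joined to an aroylpalladium centre screened by two ortho substituents. If this union is slow, several diversions open:
- loss of CO followed by direct arylation;
- hydrodeiodination;
- O-acylation that is not corrected;
- deactivation of the catalyst by the chelating α-alkoxy enolate.

The fallback sets out from 2 and 12 and returns at 16. Aryllithium 3, generated as in step 2, is quenched with N,N-dimethylformamide to give 2,4-dimethoxy-6-(methoxymethoxy)benzaldehyde F1. The lithium enolate of 12 (LiN(i-Pr)2, THF, −78 °C) adds to F1 and is quenched cold. This gives 3-[2,4-dimethoxy-6-(methoxymethoxy)phenyl]-1-[2,4-dimethoxy-5-(methoxymethoxy)phenyl]-3-hydroxy-2-methoxypropan-1-one F2, a diastereomer mixture of no consequence. Dess–Martin periodinane (NaHCO3, CH2Cl2) oxidises F2 to 16. C4 then comes from a formyl group, and C3–C4 forms by aldol addition instead of acylation. Total and longest line each grow by one step.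

**Step 2.** Metalation may fall partly between the two methoxy groups or stay incomplete, which would give a regioisomeric or unreacted arene that is hard to remove after iodination. The fallback sets out from 1 and returns at 4, and it replaces anionic by electrophilic substitution. N-Iodosuccinimide in MeCN at low temperature should iodinate the free phenol at the less screened activated position, ortho to OH and para to one methoxy group. This gives 2-iodo-3,5-dimethoxyphenol F3. Acetal formation as in step 1 then gives 4. The step count is unchanged.

**Step 5.** Aryllithium 10 may act as a base on the acidic α-methylene group of 9, or trigger base-induced breakdown of the N-methoxy amide. Either would return the debrominated arene. The fallback sets out from 8 and returns at 12 with the polarity reversed. Bromine–lithium exchange and a quench with N,N-dimethylformamide give 2,4-dimethoxy-5-(methoxymethoxy)benzaldehyde F4. Methoxymethyllithium, made from Bu3SnCH2OMe and n-BuLi in THF at −78 °C, adds to F4 to give 1-[2,4-dimethoxy-5-(methoxymethoxy)phenyl]-2-methoxyethan-1-ol F5. MnO2 in CH2Cl2 oxidises this benzylic alcohol to 12.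

**Step 7.** Three events share one pot. The most likely trouble concerns ring B once its phenol is free. The formaldehyde equivalents released from the acetals may be captured at the activated position ortho to that phenol, and the hydroquinone monoether may oxidise in hot acid. The fallback changes the protecting-group plan. It sets out from 7 and returns at 18.
- Benzyl bromide and K2CO3 in DMF give 1-(benzyloxy)-5-bromo-2,4-dimethoxybenzene F6.
- The operations of step 5 give 1-[5-(benzyloxy)-2,4-dimethoxyphenyl]-2-methoxyethan-1-one F7.
- The operations of step 6 with 4 and 13 give 1-[2,4-dimethoxy-6-(methoxymethoxy)phenyl]-3-[5-(benzyloxy)-2,4-dimethoxyphenyl]-2-methoxypropane-1,3-dione F8.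
- Methanolic HCl now frees only the ring-A phenol and closes the ring to the neutral 5'-benzyloxy-3,5,7,2',4'-pentamethoxyflavone F9.
- Hydrogenolysis (H2, palladium on carbon, EtOAc/MeOH, rt) gives 18.

This costs one more step.

## Further compounds

F1 | step 6 | 2,4-dimethoxy-6-(methoxymethoxy)benzaldehyde | COCOc1cc(OC)cc(OC)c1C=O
F2 | step 6 | 3-[2,4-dimethoxy-6-(methoxymethoxy)phenyl]-1-[2,4-dimethoxy-5-(methoxymethoxy)phenyl]-3-hydroxy-2-methoxypropan-1-one (racemic diastereomer mixture) | COCOc1cc(OC)cc(OC)c1C(O)C(OC)C(=O)c1cc(OCOC)c(OC)cc1OC
F3 | step 2 | 2-iodo-3,5-dimethoxyphenol | COc1cc(O)c(I)c(OC)c1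
F4 | step 5 | 2,4-dimethoxy-5-(methoxymethoxy)benzaldehyde | COCOc1cc(C=O)c(OC)cc1OC
F5 | step 5 | 1-[2,4-dimethoxy-5-(methoxymethoxy)phenyl]-2-methoxyethan-1-ol (racemic) | COCC(O)c1cc(OCOC)c(OC)cc1OC
F6 | step 7 | 1-(benzyloxy)-5-bromo-2,4-dimethoxybenzene | COc1cc(OC)c(OCc2ccccc2)cc1Br
F7 | step 7 | 1-[5-(benzyloxy)-2,4-dimethoxyphenyl]-2-methoxyethan-1-one | COCC(=O)c1cc(OCc2ccccc2)c(OC)cc1OC
F8 | step 7 | 1-[2,4-dimethoxy-6-(methoxymethoxy)phenyl]-3-[5-(benzyloxy)-2,4-dimethoxyphenyl]-2-methoxypropane-1,3-dione (chelated enol) | COCOc1cc(OC)cc(OC)c1C(=O)/C(OC)=C(\O)c1cc(OCc2ccccc2)c(OC)cc1OC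
F9 | step 7 | 5'-benzyloxy-3,5,7,2',4'-pentamethoxyflavone | COc1cc(OC)c2c(=O)c(OC)c(-c3cc(OCc4ccccc4)c(OC)cc3OC)oc2c1
A1 | alternative 1 | kojic acid | OCc1cc(=O)c(O)co1
A2 | alternative 1 | 2-[5-(benzyloxy)-2,4-dimethoxyphenyl]-6-(diazoacetyl)-3-methoxy-4H-pyran-4-one | [N-]=[N+]=CC(=O)c1cc(=O)c(OC)c(-c2cc(OCc3ccccc3)c(OC)cc2OC)o1
A3 | alternative 1 | methoxyacetylene | COC#C
A4 | alternative 1 | 5'-benzyloxy-5-hydroxy-3,7,2',4'-tetramethoxyflavone | COc1cc(O)c2c(=O)c(OC)c(-c3cc(OCc4ccccc4)c(OC)cc3OC)oc2c1
A5 | alternative 2 | 2-hydroxy-4,6-dimethoxybenzaldehyde | COc1cc(O)c(C=O)c(OC)c1
A6 | alternative 2 | 1-[5-(benzyloxy)-2,4-dimethoxyphenyl]-2-methoxyethan-1-one | COCC(=O)c1cc(OCc2ccccc2)c(OC)cc1OC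
A7 | alternative 2 | 5'-benzyloxy-3,5,7,2',4'-pentamethoxyflavylium chloride | COc1cc(OC)c2cc(OC)c(-c3cc(OCc4ccccc4)c(OC)cc3OC)[o+]c2c1.[Cl-]
A8 | alternative 3 | 3,5-dimethoxy-2-(trimethylsilyl)phenyl trifluoromethanesulfonate | COc1cc(OC)c([Si](C)(C)C)c(OS(=O)(=O)C(F)(F)F)c1
A9 | alternative 3 | 3,5-dimethoxybenzyne | COC1=CC(OC)=CC#C1
A10 | alternative 3 | 3-[5-(benzyloxy)-2,4-dimethoxyphenyl]prop-2-ynoic acid | OC(=O)C#Cc1cc(OCc2ccccc2)c(OC)cc1OC
A11 | alternative 3 | 5'-benzyloxy-5,7,2',4'-tetramethoxyflavone | COc1cc(OC)c2c(=O)cc(-c3cc(OCc4ccccc4)c(OC)cc3OC)oc2c1
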